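**Plan**

1. Retrosynthesis (chain atoms C1 = CO2H to C9 = CH2 on chroman C-2): cut C2=C3 (Z-selective olefination of a C3 aldehyde), then the C7–C8 σ-bond, then chroman O1–C2 together with C8–C9 (oxypalladation/carbonylation), then aryl–CH2 (C4a–C4).
2. Forward: the benzene ring is bought; the pyran ring of the chroman is closed in step 3; the chain is joined at C7–C8 in step 7 and completed at C1–C2 in step 9.
3. Enabling feature: chain atoms C3–C7 with the 6-methyl group, plus an oxygen on C3 (the later enoate β-carbon, free to carry O), are a ring-opened 5-methyl-3,4-dihydro-2H-pyran. In that temporary ring O and C5 are held cis across C6=C7, so a 1,2-metalate shift that brings C8 onto C7 with inversion and expels the ring oxygen should give only the 6E olefin.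
4. The helper oxygen then serves as the C3 aldehyde and leaves as phosphate in step 9.
5. Stereochemistry: chroman C-2 (R in the target) from enantioselective Pd(II)/BOXAX oxypalladation (step 3); 6E from ring geometry plus inversion (step 7); 2Z from Still–Gennari olefination (step 9).

Key step: step 7

Assumption: (S,S)-Bn-BOXAX is taken to direct the oxypalladation in step 3 to the alkene face that gives the (S)-ester 6, by analogy with closely related 2-(3-methylbut-3-enyl)phenols; if the sense is opposite, the (R,R)-ligand is used and nothing else changes.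
Assumption: compounds 1, 3, 9 and 17 are taken as commercially available.

**Route**

Step 1
Reactants: 1 4-methoxy-2-methylphenol
Product: 2 2-bromo-4-methoxy-6-methylphenol
Conditions: NBS (1.0 eq), i-Pr2NH (10 mol%), CH2Cl2, 0 °C
Reagents that add atoms: N-bromosuccinimide, O=C1CCC(=O)N1Br
Why: Amine-mediated electrophilic aromatic bromination should deliver bromine ortho to the free hydroxyl, the strongest activating group, whose para position and other ortho position are blocked by OMe and CH3.

Step 2
Reactants: 2 2-bromo-4-methoxy-6-methylphenol, 3 4-bromo-2-methylbut-1-ene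
Product: 5 4-methoxy-2-methyl-6-(3-methylbut-3-en-1-yl)phenol, via homoallylzinc bromide 4 (not isolated)
Conditions: 3, Zn dust, LiCl, THF, 50 °C; then 2, Pd(OAc)2 (2 mol%), SPhos (4 mol%), THF, 25 °C; aq NH4Cl
Reagents that add atoms: none
Why: Negishi sp2–sp3 cross-coupling, in which the primary alkylzinc halide should be transferred by the Pd/biarylphosphine catalyst faster than it is protonated by the phenol and reductive elimination should outrun β-hydride elimination, so the terminal 1,1-disubstituted alkene stays in place.

Step 3
Reactants: 5 4-methoxy-2-methyl-6-(3-methylbut-3-en-1-yl)phenol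
Product: 6 methyl 2-[(2S)-6-methoxy-2,8-dimethyl-3,4-dihydro-2H-chromen-2-yl]acetate
Conditions: Pd(OCOCF3)2 (5 mol%), (S,S)-Bn-BOXAX (20 mol%), p-benzoquinone (4 eq), CO (1 atm), MeOH, 20 °C
Reagents that add atoms: carbon monoxide, [C-]#[O+]; methanol, CO
Why: Enantioselective domino Wacker-type oxypalladation/methoxycarbonylation, in which the phenol adds 6-exo-trig to the Pd(II)-bound alkene, the resulting σ-alkylpalladium has no β-hydrogen and therefore inserts CO and is methanolysed, and the C-2 stereocentre is set by the chiral bis(oxazoline)–Pd complex selecting one alkene face.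

Step 4
Reactants: 6 methyl 2-[(2S)-6-methoxy-2,8-dimethyl-3,4-dihydro-2H-chromen-2-yl]acetate
Product: 7 2-[(2S)-6-methoxy-2,8-dimethyl-3,4-dihydro-2H-chromen-2-yl]ethan-1-ol
Conditions: LiAlH4, THF, 0 °C; aqueous work-up (Rochelle salt)
Reagents that add atoms: none
Why: Hydride reduction of the ester to the primary alcohol, which leaves the quaternary stereocentre (no acidic hydrogen) and both aryl ethers untouched.

Step 5
Reactants: 7 2-[(2S)-6-methoxy-2,8-dimethyl-3,4-dihydro-2H-chromen-2-yl]ethan-1-ol
Product: 8 (2S)-2-(2-iodoethyl)-6-methoxy-2,8-dimethyl-3,4-dihydro-2H-chromene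
Conditions: PPh3, I2, imidazole, CH2Cl2, 0 → 20 °C
Reagents that add atoms: iodine, II
Why: Appel-type iodination, an SN2 displacement of the oxyphosphonium group at the unhindered primary carbon, remote from the stereocentre.

Step 6
Reactants: 9 5-bromo-3,4-dihydro-2H-pyran
Product: 10 5-methyl-3,4-dihydro-2H-pyran
Conditions: MeMgBr (1.2 eq), Ni(dppp)Cl2 (2 mol%), Et2O, 0 °C → reflux; fractional distillation
Reagents that add atoms: methylmagnesium bromide, C[Mg]Br
Why: Kumada–Corriu coupling, in which nickel should insert into the alkenyl C–Br bond far faster than into the enol ether C–O bond, so methyl replaces bromine at C-5.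

Step 7
Reactants: 8 (2S)-2-(2-iodoethyl)-6-methoxy-2,8-dimethyl-3,4-dihydro-2H-chromene, 10 5-methyl-3,4-dihydro-2H-pyran
Product: 15 (4E)-7-[(2R)-6-methoxy-2,8-dimethyl-3,4-dihydro-2H-chromen-2-yl]-4-methylhept-4-en-1-ol, via lithiated dihydropyran 11 (not isolated), via alkyllithium 12 (not isolated), via mixed lithium cuprate 13 (not isolated), via alkenylcopper alkoxide 14 (not isolated)
Conditions: 10 (1.3 eq), t-BuLi, THF–pentane, −78 → 0 °C; separately 8, t-BuLi (2.1 eq), Et2O, −78 °C, then CuBr·SMe2 (1.0 eq), Et2O–Me2S, −78 → −40 °C; combine at −78 °C, warm to 20 °C; aq NH4Cl–NH3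
Reagents that add atoms: none
Why: The alkylcopper formed from 12 and the α-lithiated enol ether 11 give the ate complex 13, in which the only sp3 ligand migrates from copper to the metal-bearing ring carbon in the plane of the double bond and anti to the C–O bond while the ring oxygen leaves as lithium alkoxide (1,2-metalate rearrangement with inversion at the alkenyl carbon), and aqueous protonolysis of the C–Cu bond of 14 then occurs with retention. The closest known reaction type is the 1,2-metalate rearrangement of cuprates of α-lithiated 2,3-dihydrofurans and 3,4-dihydro-2H-pyrans to (E)-alkenols, long used for stereodefined isoprenoid olefins, here run on a pyran that carries a 5-methyl group. No ring is closed: the temporary dihydropyran ring is opened and the chroman ring is not touched. No stereocentre is formed, and chroman C-2, which has no hydrogen and is three bonds from the carbanion, cannot be scrambled; the one new stereo-element, the C6=C7 geometry of the target (C4=C5 of 15), is controlled by the ring, which holds O and C-4 cis on the enol ether double bond, so that inversion places the incoming CH2 (C8) trans to the tether and cis to the methyl group, i.e. E. The selectivities needed are transfer of the alkyl rather than the alkenyl ligand and a shift that outruns β-hydride loss from the alkylcopper: the complex holds a single sp3 ligand, the antiperiplanar C–O bond is fixed by the ring, and expulsion of the alkoxide makes the shift irreversible; a nickel-catalysed ring opening with a Grignard reagent would go with retention and give the Z isomer, which is why the metalate pathway is chosen.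

Step 8
Reactants: 15 (4E)-7-[(2R)-6-methoxy-2,8-dimethyl-3,4-dihydro-2H-chromen-2-yl]-4-methylhept-4-en-1-ol
Product: 16 (4E)-7-[(2R)-6-methoxy-2,8-dimethyl-3,4-dihydro-2H-chromen-2-yl]-4-methylhept-4-enal
Conditions: Dess–Martin periodinane (1.2 eq), CH2Cl2, 0 → 20 °C
Reagents that add atoms: none
Why: Dess–Martin oxidation of the primary alcohol to the aldehyde under near-neutral conditions that should leave the trisubstituted alkene and the electron-rich arene untouched.

Step 9
Reactants: 16 (4E)-7-[(2R)-6-methoxy-2,8-dimethyl-3,4-dihydro-2H-chromen-2-yl]-4-methylhept-4-enal, 17 ethyl 2-[bis(2,2,2-trifluoroethoxy)phosphoryl]propanoate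
Product: 18 ethyl (2Z,6E)-9-[(2R)-6-methoxy-2,8-dimethyl-3,4-dihydro-2H-chromen-2-yl]-2,6-dimethylnona-2,6-dienoate
Conditions: 17, KHMDS, 18-crown-6, THF, −78 °C; then 16, −78 °C
Reagents that add atoms: none
Why: Still–Gennari variant of the Horner–Wadsworth–Emmons olefination, in which the electron-poor bis(trifluoroethyl) phosphonate and the dissociated potassium counter-ion make elimination from the kinetic adduct faster than its equilibration, which should give the (Z)-2-methyl enoate with the chain cis to the ester.

Step 10
Reactants: 18 ethyl (2Z,6E)-9-[(2R)-6-methoxy-2,8-dimethyl-3,4-dihydro-2H-chromen-2-yl]-2,6-dimethylnona-2,6-dienoate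
Product: 19 (2Z,6E)-9-[(2R)-6-methoxy-2,8-dimethyl-3,4-dihydro-2H-chromen-2-yl]-2,6-dimethylnona-2,6-dienoic acid
Conditions: LiOH, THF–H2O (3:1), 40 °C; then 1 M HCl to pH 3
Reagents that add atoms: lithium hydroxide, [Li+].[OH-]
Why: Saponification (BAc2) of the ethyl ester followed by mild acidification, conditions under which the Z enoate should not isomerise and the tertiary alkyl aryl ether should survive.

**Compound list**

1 | 4-methoxy-2-methylphenol | COc1ccc(O)c(C)c1 | starting material
2 | 2-bromo-4-methoxy-6-methylphenol | COc1cc(C)c(O)c(Br)c1 | intermediate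
3 | 4-bromo-2-methylbut-1-ene | C=C(C)CCBr | starting material
4 | (3-methylbut-3-en-1-yl)zinc bromide | C=C(C)CC[Zn]Br | intermediate
5 | 4-methoxy-2-methyl-6-(3-methylbut-3-en-1-yl)phenol | COc1cc(C)c(O)c(CCC(C)=C)c1 | intermediate
6 | methyl 2-[(2S)-6-methoxy-2,8-dimethyl-3,4-dihydro-2H-chromen-2-yl]acetate | COc1cc(C)c2c(c1)CC[C@@](C)(CC(=O)OC)O2 | intermediate
7 | 2-[(2S)-6-methoxy-2,8-dimethyl-3,4-dihydro-2H-chromen-2-yl]ethan-1-ol | COc1cc(C)c2c(c1)CC[C@@](C)(CCO)O2 | intermediate
8 | (2S)-2-(2-iodoethyl)-6-methoxy-2,8-dimethyl-3,4-dihydro-2H-chromene | COc1cc(C)c2c(c1)CC[C@@](C)(CCI)O2 | intermediate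
9 | 5-bromo-3,4-dihydro-2H-pyran | BrC1=COCCC1 | starting material
10 | 5-methyl-3,4-dihydro-2H-pyran | CC1=COCCC1 | intermediate
11 | 6-lithio-5-methyl-3,4-dihydro-2H-pyran | [Li]C1=C(C)CCCO1 | intermediate
12 | 2-(6-methoxy-2,8-dimethylchroman-2-yl)ethyllithium, configuration at C-2 as in 8 | COc1cc(C)c2c(c1)CC[C@@](C)(CC[Li])O2 | intermediate
13 | lithium [2-(6-methoxy-2,8-dimethylchroman-2-yl)ethyl](5-methyl-3,4-dihydro-2H-pyran-6-yl)cuprate, configuration at C-2 as in 8 | [Li+].COc1cc(C)c2c(c1)CC[C@@](C)(CC[Cu-]C1=C(C)CCCO1)O2 | intermediate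
14 | lithium alkoxide of the ring-opened alkenylcopper: Cu on the chain carbon that now bears the chromanylethyl group, this group cis to the methyl, Cu cis to the (CH2)3O– tether | [Li+].COc1cc(C)c2c(c1)CC[C@@](C)(CC/C([Cu])=C(\C)CCC[O-])O2 | intermediate
15 | (4E)-7-[(2R)-6-methoxy-2,8-dimethyl-3,4-dihydro-2H-chromen-2-yl]-4-methylhept-4-en-1-ol | COc1cc(C)c2c(c1)CC[C@@](C)(CC/C=C(\C)CCCO)O2 | intermediate
16 | (4E)-7-[(2R)-6-methoxy-2,8-dimethyl-3,4-dihydro-2H-chromen-2-yl]-4-methylhept-4-enal | COc1cc(C)c2c(c1)CC[C@@](C)(CC/C=C(\C)CCC=O)O2 | intermediate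
17 | ethyl 2-[bis(2,2,2-trifluoroethoxy)phosphoryl]propanoate | CCOC(=O)C(C)P(=O)(OCC(F)(F)F)OCC(F)(F)F | starting material
18 | ethyl (2Z,6E)-9-[(2R)-6-methoxy-2,8-dimethyl-3,4-dihydro-2H-chromen-2-yl]-2,6-dimethylnona-2,6-dienoate | COc1cc(C)c2c(c1)CC[C@@](C)(CC/C=C(\C)CC/C=C(/C)C(=O)OCC)O2 | intermediate
19 | (2Z,6E)-9-[(2R)-6-methoxy-2,8-dimethyl-3,4-dihydro-2H-chromen-2-yl]-2,6-dimethylnona-2,6-dienoic acid | COc1cc(C)c2c(c1)CC[C@@](C)(CC/C=C(\C)CC/C=C(/C)C(=O)O)O2 | target

**Summary**

Total step count: 10. Longest linear sequence: 9 steps (steps 1–5 and 7–10, from 1); step 6 is a one-step branch.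

Steps most likely to fail:

1. Step 7. The 1,2-shift in the six-membered, methyl-substituted enol ether complex may be slower than thermal decay (β-hydride loss) of the primary alkylcopper ligand, or the complex may be protonated unchanged on work-up, so that the C7–C8 bond is not formed. The fallback sets out from 8 and comes back at 15. Pent-4-yn-1-ol is methylaluminated (AlMe3, cat. Cp2ZrCl2, CH2Cl2; syn addition) to the (E)-alkenylalane F1, which iodine converts into (E)-5-iodo-4-methylpent-4-en-1-ol F2. Compound 8 is lithiated to 12 as in step 7 and trapped with B-methoxy-9-BBN as the lithium borinate F3. B-alkyl Suzuki–Miyaura coupling of F3 with F2 (Pd(dppf)Cl2, K3PO4, DMF–H2O, 20 °C) then joins the same two carbons with retention of the olefin geometry, which in this variant is set beforehand by the carbometalation.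

2. Step 3. Discrimination between the two alkene faces in the oxypalladation may be insufficient, which would erode the enantiomeric purity of the only stereocentre. The fallback sets out from 5 and comes back at 6. The oxypalladation/methoxycarbonylation is run with an achiral Pd(II) catalyst to give the racemic ester F4, and the enantiomers are separated by preparative chromatography on a chiral stationary phase. The (R)-ester F5 is set aside and the (S)-ester is 6, so the stereocentre comes from resolution and not from asymmetric catalysis.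

3. Step 2. Protonolysis of the alkylzinc reagent by the phenol and slow oxidative addition to the electron-rich ortho-bromophenoxide may stall the coupling. The fallback sets out from 2 and comes back at 5. Heck arylation of but-3-en-2-ol with 2 (Pd(OAc)2, Bu4NCl, NaHCO3, DMF, 80 °C), in which β-hydride elimination towards the carbinol carbon delivers the saturated ketone, gives 4-(2-hydroxy-5-methoxy-3-methylphenyl)butan-2-one F6. Wittig methylenation (Ph3P=CH2, 3 eq, THF) then gives 5.

Further compounds
F1 | step 7 | (E)-alkenylalane from pent-4-yn-1-ol: dimethylaluminium on the terminal alkene carbon cis to the new methyl, hydroxyl as its dimethylaluminium alkoxide | C[Al](C)/C=C(\C)CCCO[Al](C)C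
F2 | step 7 | (E)-5-iodo-4-methylpent-4-en-1-ol | I/C=C(\C)CCCO
F3 | step 7 | lithium B-[2-(6-methoxy-2,8-dimethylchroman-2-yl)ethyl]-B-methoxy-9-borabicyclo[3.3.1]nonane borinate, configuration at C-2 as in 8 | [Li+].COc1cc(C)c2c(c1)CC[C@@](C)(CC[B-]1(OC)C3CCCC1CCC3)O2
F4 | step 3 | racemic methyl 2-(6-methoxy-2,8-dimethyl-3,4-dihydro-2H-chromen-2-yl)acetate | COc1cc(C)c2c(c1)CCC(C)(CC(=O)OC)O2
F5 | step 3 | methyl 2-[(2R)-6-methoxy-2,8-dimethyl-3,4-dihydro-2H-chromen-2-yl]acetate | COc1cc(C)c2c(c1)CC[C@](C)(CC(=O)OC)O2
F6 | step 2 | 4-(2-hydroxy-5-methoxy-3-methylphenyl)butan-2-one | COc1cc(C)c(O)c(CCC(C)=O)c1
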